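**Retrosynthetic overview**

1. Feature: ring A carries C5–OH next to fusion carbon C4a, then C6–OH, C7–CO2H and C8–H. This is the pattern left when a 5-substituted 2-benzyloxyfuran-3-carboxylate (C6, C7, C8, C8a) is merged with a tethered terminal alkyne (C4a, C5) and the furan oxygen is passed on to C5.
2. Key disconnection: C4a–C8a and C5–C6 by gold-catalysed furan–yne cycloisomerisation of an acyclic furan–yne that already holds all four stereocentres; ring B closes first, ring A second, in one step.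
3. The furan is built on a terminal alkyne with dibenzyl diazomalonate in two stages (cyclopropenation, then ring-opening cycloisomerisation), because an aliphatic alkyne gives the cyclopropene, not the furan, with Rh2(OAc)4. The C4 alkyne is carried as its triisopropylsilyl derivative so the two alkynes stay distinguishable, and the acetates are put on only after the last basic step.
4. C1 and C1′ come from an Ireland–Claisen rearrangement (chirality transfer from an (S,E)-allylic alcohol, Z ketene acetal); C4 from (R)-citronellal; C5′ from methyl (S)-3-hydroxy-2-methylpropanoate.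
5. End game: hydrogenolysis of the benzyl ether and benzyl ester.

Key step: step 20

Remark on locants: tetralin C1 bears the side chain, C4 the methyl, C4a/C8a are the fusion carbons, C5 and C6 bear OH, C7 bears CO2H, C8 bears H; the side chain is C1′(C7′H2OAc)–C2′–C3′–C4′–C5′(CH3)–C6′H2OAc.
Assumption: commercial (R)-citronellal of high enantiomeric purity is used, so that C4 enters as a single configuration.

**Fragment 1 (acid, C7′ and C1′–C6′)**

Step 1
Reactants: 1 methyl (S)-3-hydroxy-2-methylpropanoate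
Product: 2 methyl (S)-3-(tert-butyldimethylsilyloxy)-2-methylpropanoate
Conditions: TBSCl, imidazole, DMF, 0 → 23 °C
Reagents that add atoms: tert-butyldimethylsilyl chloride, CC(C)(C)[Si](C)(C)Cl
Why: Imidazole-assisted silylation of the primary alcohol masks the future C6′ oxygen through the basic and reducing steps, and the stereocentre (future C5′) is not involved.

Step 2
Reactants: 2 methyl (S)-3-(tert-butyldimethylsilyloxy)-2-methylpropanoate
Product: 3 (S)-3-(tert-butyldimethylsilyloxy)-2-methylpropanal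
Conditions: DIBAL-H (1.1 equiv), CH2Cl2, −78 °C; aq. Rochelle salt
Reagents that add atoms: none
Why: Partial ester reduction with DIBAL-H at −78 °C stops at the aluminium hemiacetal, which releases the aldehyde only on work-up, and the α-stereocentre should hold if the aldehyde is used cold and without storage.

Step 3
Reactants: 3 (S)-3-(tert-butyldimethylsilyloxy)-2-methylpropanal
Product: 4 (4Z,6R)-7-(tert-butyldimethylsilyloxy)-6-methylhept-4-enoic acid
Conditions: (3-carboxypropyl)triphenylphosphonium bromide, NaHMDS (2.1 equiv), THF, 0 °C; then 3, −78 → 23 °C; aq. HCl to pH 3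
Reagents that add atoms: (3-carboxypropyl)triphenylphosphonium bromide, [Br-].OC(=O)CCC[P+](c1ccccc1)(c1ccccc1)c1ccccc1
Why: Wittig olefination with the preformed, non-stabilised carboxylate ylide should add to the aldehyde at −78 °C faster than the aldehyde enolises, giving the (Z)-alkenoic acid with C5′ intact and carbons C3′, C2′, C1′ and C7′ in place.

Step 4
Reactants: 4 (4Z,6R)-7-(tert-butyldimethylsilyloxy)-6-methylhept-4-enoic acid
Product: 5 (R)-7-(tert-butyldimethylsilyloxy)-6-methylheptanoic acid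
Conditions: H2 (1 atm), 10% Pd/C, EtOAc, 23 °C
Reagents that add atoms: none
Why: Heterogeneous catalytic hydrogenation removes the alkene (whose geometry is therefore irrelevant) under neutral conditions that leave the silyl ether and the stereocentre untouched.

**Fragment 2 (allylic alcohol, C1–C4 and the masked C4 alkyne)**

Step 5
Reactants: 6 (R)-citronellal
Product: 8 (R)-3,7-dimethyloct-6-en-1-yne, via alkenyl nonaflate 7 (not isolated)
Conditions: nonafluorobutanesulfonyl fluoride (NfF), phosphazene base P2-Et (2.2 equiv), DMF, −20 → 23 °C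
Reagents that add atoms: none
Why: One-pot nonaflation–elimination of an enolisable aldehyde: the phosphazene base forms the enolate, NfF traps it as alkenyl nonaflate 7 and a second equivalent of base eliminates nonaflate, so CH2–CHO becomes C≡CH with no change in carbon count and the adjacent stereocentre (future C4), which is never deprotonated, is kept.

Step 6
Reactants: 8 (R)-3,7-dimethyloct-6-en-1-yne
Product: 9 (R)-(3,7-dimethyloct-6-en-1-yn-1-yl)triisopropylsilane
Conditions: n-BuLi, THF, −78 °C; TIPSCl, −78 → 23 °C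
Reagents that add atoms: triisopropylsilyl chloride, CC(C)[Si](Cl)(C(C)C)C(C)C
Why: Deprotonation of the terminal alkyne and C-silylation of the acetylide; the triisopropylsilyl group is chosen because it survives K2CO3/MeOH in step 14 and shields this alkyne from the rhodium carbenoid in step 16.

Step 7
Reactants: 9 (R)-(3,7-dimethyloct-6-en-1-yn-1-yl)triisopropylsilane
Product: 11 (R)-4-methyl-6-(triisopropylsilyl)hex-5-ynal, via ozonide 10 (not isolated)
Conditions: O3, CH2Cl2, −78 °C, stopped when the alkene is consumed (indicator dye); PPh3, −78 → 23 °C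
Reagents that add atoms: ozone, [O-][O+]=O
Why: Ozonolysis with reductive work-up cleaves the electron-rich trisubstituted alkene far faster than the silylated alkyne and gives the aldehyde whose carbon becomes C1.

Step 8
Reactants: 11 (R)-4-methyl-6-(triisopropylsilyl)hex-5-ynal
Product: 12 (3E,7R)-7-methyl-9-(triisopropylsilyl)non-3-en-8-yn-2-one
Conditions: Ph3P=CHC(O)CH3, CH2Cl2, 40 °C
Reagents that add atoms: 1-(triphenylphosphoranylidene)propan-2-one, CC(=O)C=P(c1ccccc1)(c1ccccc1)c1ccccc1
Why: Wittig olefination with a stabilised ylide should give the (E)-enone.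

Step 9
Reactants: 12 (3E,7R)-7-methyl-9-(triisopropylsilyl)non-3-en-8-yn-2-one
Product: 13 (2S,3E,7R)-7-methyl-9-(triisopropylsilyl)non-3-en-8-yn-2-ol
Conditions: (R)-2-methyl-CBS-oxazaborolidine (15 mol%), catecholborane, toluene, −78 °C
Reagents that add atoms: none
Why: Corey–Bakshi–Shibata reduction: the (R)-oxazaborolidine binds the ketone with the alkenyl group as the large substituent and delivers hydride from catecholborane to give the (S)-carbinol, while the low temperature avoids conjugate reduction and hydroboration of the alkyne.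

**Union, C1/C1′ and the 1,7-diyne**

Step 10
Reactants: 5 (R)-7-(tert-butyldimethylsilyloxy)-6-methylheptanoic acid; 13 (2S,3E,7R)-7-methyl-9-(triisopropylsilyl)non-3-en-8-yn-2-ol
Product: 14 (2S,3E,7R)-7-methyl-9-(triisopropylsilyl)non-3-en-8-yn-2-yl (R)-7-(tert-butyldimethylsilyloxy)-6-methylheptanoate
Conditions: DCC, DMAP (cat.), CH2Cl2, 0 → 23 °C
Reagents that add atoms: none
Why: Steglich esterification (carbodiimide activation with DMAP acyl transfer) joins fragments 1 and 2 and breaks only the O–H bond of the carbinol, so its configuration is retained.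

Step 11
Reactants: 14 (2S,3E,7R)-7-methyl-9-(triisopropylsilyl)non-3-en-8-yn-2-yl (R)-7-(tert-butyldimethylsilyloxy)-6-methylheptanoate
Product: 17 (2S,3R,4E)-2-[(4R)-5-(tert-butyldimethylsilyloxy)-4-methylpentyl]-3-[(3R)-3-methyl-5-(triisopropylsilyl)pent-4-yn-1-yl]hex-4-en-1-ol, via Z silyl ketene acetal 15 (not isolated), via silyl ester 16 (not isolated)
Conditions: LDA, THF/DMPU, −78 °C; TBSCl, −78 → 40 °C; then LiAlH4, 0 °C
Reagents that add atoms: none
Why: Ireland–Claisen rearrangement: LDA in THF/DMPU should give the ester enolate with the alkyl chain cis to O–Li, silylation fixes it as Z ketene acetal 15, and the chair transition state with the carbinol methyl group equatorial passes the (S) configuration of the carbinol on to C1 and sets C1′ syn to it, after which LiAlH4 reduces silyl ester 16 in the same flask.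

Step 12
Reactants: 17 (2S,3R,4E)-2-[(4R)-5-(tert-butyldimethylsilyloxy)-4-methylpentyl]-3-[(3R)-3-methyl-5-(triisopropylsilyl)pent-4-yn-1-yl]hex-4-en-1-ol
Product: 18 (2S,3R,4E)-1-(tert-butyldimethylsilyloxy)-2-[(4R)-5-(tert-butyldimethylsilyloxy)-4-methylpentyl]-3-[(3R)-3-methyl-5-(triisopropylsilyl)pent-4-yn-1-yl]hex-4-ene
Conditions: TBSCl, imidazole, CH2Cl2, 23 °C
Reagents that add atoms: tert-butyldimethylsilyl chloride, CC(C)(C)[Si](C)(C)Cl
Why: Silyl ether formation protects the new C7′ hydroxyl, which would otherwise form a lactol with the C1 aldehyde and undergo O–H insertion with the rhodium carbenoid.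

Step 13
Reactants: 18 (2S,3R,4E)-1-(tert-butyldimethylsilyloxy)-2-[(4R)-5-(tert-butyldimethylsilyloxy)-4-methylpentyl]-3-[(3R)-3-methyl-5-(triisopropylsilyl)pent-4-yn-1-yl]hex-4-ene
Product: 20 (2S,3S,7R)-8-(tert-butyldimethylsilyloxy)-3-[(tert-butyldimethylsilyloxy)methyl]-7-methyl-2-[(3R)-3-methyl-5-(triisopropylsilyl)pent-4-yn-1-yl]octanal, via ozonide 19 (not isolated)
Conditions: O3, CH2Cl2, −78 °C, stopped when the alkene is consumed (indicator dye); PPh3, −78 → 23 °C
Reagents that add atoms: ozone, [O-][O+]=O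
Why: Ozonolysis of the 1,2-disubstituted alkene next to the hindered silyl alkyne with reductive work-up gives the α-branched aldehyde, which is used at once so that C1 does not epimerise.

Step 14
Reactants: 20 (2S,3S,7R)-8-(tert-butyldimethylsilyloxy)-3-[(tert-butyldimethylsilyloxy)methyl]-7-methyl-2-[(3R)-3-methyl-5-(triisopropylsilyl)pent-4-yn-1-yl]octanal
Product: 21 (3S,4S,8R)-9-(tert-butyldimethylsilyloxy)-4-[(tert-butyldimethylsilyloxy)methyl]-8-methyl-3-[(3R)-3-methyl-5-(triisopropylsilyl)pent-4-yn-1-yl]non-1-yne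
Conditions: dimethyl (1-diazo-2-oxopropyl)phosphonate, K2CO3, MeOH, 0 → 23 °C
Reagents that add atoms: dimethyl (1-diazo-2-oxopropyl)phosphonate, COP(=O)(OC)C(=[N+]=[N-])C(C)=O
Why: Seyferth–Gilbert homologation in the Ohira–Bestmann variant: methanolysis of the reagent gives the anion of dimethyl (diazomethyl)phosphonate, which adds to the aldehyde, and loss of phosphate and N2 with 1,2-hydride shift of the alkylidene carbene gives the terminal alkyne under conditions that the silyl ethers and the C–Si bond tolerate and that are mild enough to keep C1.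

**Furan and furan–yne**

Step 15
Reactants: 22 dibenzyl malonate
Product: 23 dibenzyl 2-diazomalonate
Conditions: 4-acetamidobenzenesulfonyl azide, Et3N, MeCN, 0 → 23 °C
Reagents that add atoms: 4-acetamidobenzenesulfonyl azide, CC(=O)Nc1ccc(cc1)S(=O)(=O)N=[N+]=[N-]
Why: Regitz diazo transfer from the sulfonyl azide to the doubly activated methylene group.

Step 16
Reactants: 21 (3S,4S,8R)-9-(tert-butyldimethylsilyloxy)-4-[(tert-butyldimethylsilyloxy)methyl]-8-methyl-3-[(3R)-3-methyl-5-(triisopropylsilyl)pent-4-yn-1-yl]non-1-yne; 23 dibenzyl 2-diazomalonate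
Product: 24 dibenzyl 2-[(1S,2S,6R)-7-(tert-butyldimethylsilyloxy)-2-[(tert-butyldimethylsilyloxy)methyl]-6-methyl-1-[(3R)-3-methyl-5-(triisopropylsilyl)pent-4-yn-1-yl]heptyl]cycloprop-2-ene-1,1-dicarboxylate
Conditions: Rh2(OAc)4 (2 mol%), CH2Cl2, 23 °C, 23 (2.5 equiv) added by syringe pump
Reagents that add atoms: none
Why: Rh2(OAc)4 turns 23 into an electrophilic rhodium carbenoid that adds to the only unhindered π bond, the terminal alkyne, in a [2+1] cyclopropenation, while the triisopropylsilyl alkyne is sterically shielded.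

Step 17
Reactants: 24 dibenzyl 2-[(1S,2S,6R)-7-(tert-butyldimethylsilyloxy)-2-[(tert-butyldimethylsilyloxy)methyl]-6-methyl-1-[(3R)-3-methyl-5-(triisopropylsilyl)pent-4-yn-1-yl]heptyl]cycloprop-2-ene-1,1-dicarboxylate
Product: 25 benzyl 2-(benzyloxy)-5-[(1S,2S,6R)-7-(tert-butyldimethylsilyloxy)-2-[(tert-butyldimethylsilyloxy)methyl]-6-methyl-1-[(3R)-3-methyl-5-(triisopropylsilyl)pent-4-yn-1-yl]heptyl]furan-3-carboxylate
Conditions: RuCl2(PPh3)3 (5 mol%), toluene, 80 °C; filtration through Et3N-deactivated silica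
Reagents that add atoms: none
Why: Transition-metal-catalysed ring-opening cycloisomerisation of a cyclopropene-3,3-dicarboxylate to a 2-alkoxyfuran: with RuCl2(PPh3)3 the ring should open at the bond between the quaternary carbon and the alkyl-bearing sp2 carbon, so that an ester carbonyl oxygen closes onto the substituted carbon and the 5-substituted 2-benzyloxyfuran-3-carboxylate results.

Step 18
Reactants: 25 benzyl 2-(benzyloxy)-5-[(1S,2S,6R)-7-(tert-butyldimethylsilyloxy)-2-[(tert-butyldimethylsilyloxy)methyl]-6-methyl-1-[(3R)-3-methyl-5-(triisopropylsilyl)pent-4-yn-1-yl]heptyl]furan-3-carboxylate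
Product: 26 benzyl 2-(benzyloxy)-5-[(1S,2S,6R)-7-hydroxy-2-(hydroxymethyl)-6-methyl-1-[(3R)-3-methylpent-4-yn-1-yl]heptyl]furan-3-carboxylate
Conditions: TBAF (4 equiv), THF, 0 → 23 °C; aq. NH4Cl
Reagents that add atoms: none
Why: Fluoride-induced desilylation cleaves both O–Si bonds and the alkynyl C–Si bond in one operation, while the benzyl ester, the benzyloxyfuran and the stereocentres are not affected.

Step 19
Reactants: 26 benzyl 2-(benzyloxy)-5-[(1S,2S,6R)-7-hydroxy-2-(hydroxymethyl)-6-methyl-1-[(3R)-3-methylpent-4-yn-1-yl]heptyl]furan-3-carboxylate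
Product: 27 benzyl 5-[(1S,2S,6R)-7-acetoxy-2-(acetoxymethyl)-6-methyl-1-[(3R)-3-methylpent-4-yn-1-yl]heptyl]-2-(benzyloxy)furan-3-carboxylate
Conditions: Ac2O, pyridine, DMAP (cat.), CH2Cl2, 0 → 23 °C
Reagents that add atoms: acetic anhydride, CC(=O)OC(C)=O
Why: DMAP-catalysed acylation of the two primary alcohols installs the acetates of the target after the last strongly basic or nucleophilic step.

**Key step and end game**

Step 20
Reactants: 27 benzyl 5-[(1S,2S,6R)-7-acetoxy-2-(acetoxymethyl)-6-methyl-1-[(3R)-3-methylpent-4-yn-1-yl]heptyl]-2-(benzyloxy)furan-3-carboxylate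
Product: 29 benzyl (5R,8S)-3-(benzyloxy)-8-[(2S,6R)-1,7-diacetoxy-6-methylheptan-2-yl]-4-hydroxy-5-methyl-5,6,7,8-tetrahydronaphthalene-2-carboxylate, via arene oxide 28 (not isolated)
Conditions: Ph3PAuNTf2 (5 mol%), 4 Å MS, CH2Cl2, 23 °C
Reagents that add atoms: none
Why: Proposed new method: Ph3PAu+ (monovalent gold) should activate the terminal alkyne of 27, the furan carbon that carries the tether (future C8a) should attack the internal alkyne carbon (future C4a) to give a spiro cyclopropyl gold carbene, the furan should then open to a dienyl gold carbene bearing the benzyl ester carbonyl, and attack of that carbonyl oxygen on the carbene carbon (future C5) should give an oxepine in equilibrium with arene oxide 28, which opens at C6 and loses the C5 proton to give phenol 29. The closest known reaction type is the gold-catalysed furan–yne cycloisomerisation to annulated phenols, which is established for alkyl- and aryl-substituted furans on short, mostly heteroatom-containing tethers but not for a 2-alkoxyfuran-3-carboxylate on an all-carbon four-atom tether. Ring B closes in a 6-exo-dig attack of C8a on the gold-bound alkyne (C4a–C8a bond), and ring A closes when the oxepine undergoes 6π-electrocyclisation to the arene oxide (C5–C6 bond). No stereocentre is formed, and C1 and C4 are spectators because neither is deprotonated or ionised in the cascade. The step needs site selectivity for C8a over C8 in the first bond formation, secured by the tether (attack through C8 would need a seven-membered ring) and by the benzyloxy group, which makes the 5-position the most nucleophilic carbon of the furan, and it needs the epoxide to open toward C6 and not C5, secured by the benzyloxy group that stabilises positive charge at C6 so that the oxygen stays on C5. It also needs the alkyne to react before the acid-sensitive alkoxyfuran is hydrolysed, for which the silver-free, non-acidic catalyst, the molecular sieves and the branching at C1 and C4 (which favours the folded conformer) are relied upon.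

Step 21
Reactants: 29 benzyl (5R,8S)-3-(benzyloxy)-8-[(2S,6R)-1,7-diacetoxy-6-methylheptan-2-yl]-4-hydroxy-5-methyl-5,6,7,8-tetrahydronaphthalene-2-carboxylate
Product: 30 (5R,8S)-8-[(2S,6R)-1,7-diacetoxy-6-methylheptan-2-yl]-3,4-dihydroxy-5-methyl-5,6,7,8-tetrahydronaphthalene-2-carboxylic acid
Conditions: H2 (1 atm), 10% Pd/C, EtOAc, 23 °C
Reagents that add atoms: none
Why: Hydrogenolysis over Pd/C cleaves the benzyl ether and the benzyl ester to the catechol acid and leaves the acetates, the arene and the benzylic stereocentres C1 and C4 alone.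

**Compound list**

1 | methyl (S)-3-hydroxy-2-methylpropanoate | OC[C@H](C)C(=O)OC | starting material
2 | methyl (S)-3-(tert-butyldimethylsilyloxy)-2-methylpropanoate | CC(C)(C)[Si](C)(C)OC[C@H](C)C(=O)OC | intermediate
3 | (S)-3-(tert-butyldimethylsilyloxy)-2-methylpropanal | CC(C)(C)[Si](C)(C)OC[C@H](C)C=O | intermediate
4 | (4Z,6R)-7-(tert-butyldimethylsilyloxy)-6-methylhept-4-enoic acid | CC(C)(C)[Si](C)(C)OC[C@H](C)/C=C\CCC(=O)O | intermediate
5 | (R)-7-(tert-butyldimethylsilyloxy)-6-methylheptanoic acid | CC(C)(C)[Si](C)(C)OC[C@H](C)CCCCC(=O)O | intermediate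
6 | (R)-citronellal, (R)-3,7-dimethyloct-6-enal | O=CC[C@H](C)CCC=C(C)C | starting material
7 | (R)-3,7-dimethylocta-1,6-dien-1-yl nonafluorobutanesulfonate, E/Z mixture | CC(C)=CCC[C@@H](C)C=COS(=O)(=O)C(F)(F)C(F)(F)C(F)(F)C(F)(F)F | intermediate (not isolated)
8 | (R)-3,7-dimethyloct-6-en-1-yne | CC(C)=CCC[C@@H](C)C#C | intermediate
9 | (R)-(3,7-dimethyloct-6-en-1-yn-1-yl)triisopropylsilane | CC(C)=CCC[C@@H](C)C#C[Si](C(C)C)(C(C)C)C(C)C | intermediate
10 | ozonide of 9: 3,3-dimethyl-5-[(3R)-3-methyl-5-(triisopropylsilyl)pent-4-yn-1-yl]-1,2,4-trioxolane, mixture at the ring carbon | CC1(C)OOC(CC[C@@H](C)C#C[Si](C(C)C)(C(C)C)C(C)C)O1 | intermediate (not isolated)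
11 | (R)-4-methyl-6-(triisopropylsilyl)hex-5-ynal | O=CCC[C@@H](C)C#C[Si](C(C)C)(C(C)C)C(C)C | intermediate
12 | (3E,7R)-7-methyl-9-(triisopropylsilyl)non-3-en-8-yn-2-one | CC(=O)/C=C/CC[C@@H](C)C#C[Si](C(C)C)(C(C)C)C(C)C | intermediate
13 | (2S,3E,7R)-7-methyl-9-(triisopropylsilyl)non-3-en-8-yn-2-ol | C[C@H](O)/C=C/CC[C@@H](C)C#C[Si](C(C)C)(C(C)C)C(C)C | intermediate
14 | (2S,3E,7R)-7-methyl-9-(triisopropylsilyl)non-3-en-8-yn-2-yl (R)-7-(tert-butyldimethylsilyloxy)-6-methylheptanoate | CC(C)(C)[Si](C)(C)OC[C@H](C)CCCCC(=O)O[C@@H](C)/C=C/CC[C@@H](C)C#C[Si](C(C)C)(C(C)C)C(C)C | intermediate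
15 | tert-butyldimethylsilyl ketene acetal of 14, Z geometry (heptanoate chain cis to OSi) | CC(C)(C)[Si](C)(C)OC[C@H](C)CCC/C=C(\O[Si](C)(C)C(C)(C)C)O[C@@H](C)/C=C/CC[C@@H](C)C#C[Si](C(C)C)(C(C)C)C(C)C | intermediate (not isolated)
16 | tert-butyldimethylsilyl (2S,3R,4E)-2-[(4R)-5-(tert-butyldimethylsilyloxy)-4-methylpentyl]-3-[(3R)-3-methyl-5-(triisopropylsilyl)pent-4-yn-1-yl]hex-4-enoate | CC(C)(C)[Si](C)(C)OC[C@H](C)CCC[C@H](C(=O)O[Si](C)(C)C(C)(C)C)[C@H](CC[C@@H](C)C#C[Si](C(C)C)(C(C)C)C(C)C)/C=C/C | intermediate (not isolated)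
17 | (2S,3R,4E)-2-[(4R)-5-(tert-butyldimethylsilyloxy)-4-methylpentyl]-3-[(3R)-3-methyl-5-(triisopropylsilyl)pent-4-yn-1-yl]hex-4-en-1-ol | CC(C)(C)[Si](C)(C)OC[C@H](C)CCC[C@H](CO)[C@H](CC[C@@H](C)C#C[Si](C(C)C)(C(C)C)C(C)C)/C=C/C | intermediate
18 | (2S,3R,4E)-1-(tert-butyldimethylsilyloxy)-2-[(4R)-5-(tert-butyldimethylsilyloxy)-4-methylpentyl]-3-[(3R)-3-methyl-5-(triisopropylsilyl)pent-4-yn-1-yl]hex-4-ene | CC(C)(C)[Si](C)(C)OC[C@H](C)CCC[C@H](CO[Si](C)(C)C(C)(C)C)[C@H](CC[C@@H](C)C#C[Si](C(C)C)(C(C)C)C(C)C)/C=C/C | intermediate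
19 | ozonide of 18 (3-methyl-1,2,4-trioxolan-5-yl in place of the propenyl group), mixture at the ring carbons | CC(C)(C)[Si](C)(C)OC[C@H](C)CCC[C@H](CO[Si](C)(C)C(C)(C)C)[C@H](CC[C@@H](C)C#C[Si](C(C)C)(C(C)C)C(C)C)C1OOC(C)O1 | intermediate (not isolated)
20 | (2S,3S,7R)-8-(tert-butyldimethylsilyloxy)-3-[(tert-butyldimethylsilyloxy)methyl]-7-methyl-2-[(3R)-3-methyl-5-(triisopropylsilyl)pent-4-yn-1-yl]octanal | CC(C)(C)[Si](C)(C)OC[C@H](C)CCC[C@H](CO[Si](C)(C)C(C)(C)C)[C@H](CC[C@@H](C)C#C[Si](C(C)C)(C(C)C)C(C)C)C=O | intermediate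
21 | (3S,4S,8R)-9-(tert-butyldimethylsilyloxy)-4-[(tert-butyldimethylsilyloxy)methyl]-8-methyl-3-[(3R)-3-methyl-5-(triisopropylsilyl)pent-4-yn-1-yl]non-1-yne | CC(C)(C)[Si](C)(C)OC[C@H](C)CCC[C@H](CO[Si](C)(C)C(C)(C)C)[C@H](CC[C@@H](C)C#C[Si](C(C)C)(C(C)C)C(C)C)C#C | intermediate
22 | dibenzyl malonate | O=C(CC(=O)OCc1ccccc1)OCc1ccccc1 | starting material
23 | dibenzyl 2-diazomalonate | [N-]=[N+]=C(C(=O)OCc1ccccc1)C(=O)OCc1ccccc1 | intermediate
24 | dibenzyl 2-[(1S,2S,6R)-7-(tert-butyldimethylsilyloxy)-2-[(tert-butyldimethylsilyloxy)methyl]-6-methyl-1-[(3R)-3-methyl-5-(triisopropylsilyl)pent-4-yn-1-yl]heptyl]cycloprop-2-ene-1,1-dicarboxylate | CC(C)(C)[Si](C)(C)OC[C@H](C)CCC[C@H](CO[Si](C)(C)C(C)(C)C)[C@H](CC[C@@H](C)C#C[Si](C(C)C)(C(C)C)C(C)C)C1=CC1(C(=O)OCc2ccccc2)C(=O)OCc2ccccc2 | intermediate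
25 | benzyl 2-(benzyloxy)-5-[(1S,2S,6R)-7-(tert-butyldimethylsilyloxy)-2-[(tert-butyldimethylsilyloxy)methyl]-6-methyl-1-[(3R)-3-methyl-5-(triisopropylsilyl)pent-4-yn-1-yl]heptyl]furan-3-carboxylate | CC(C)(C)[Si](C)(C)OC[C@H](C)CCC[C@H](CO[Si](C)(C)C(C)(C)C)[C@H](CC[C@@H](C)C#C[Si](C(C)C)(C(C)C)C(C)C)c1cc(C(=O)OCc2ccccc2)c(OCc2ccccc2)o1 | intermediate
26 | benzyl 2-(benzyloxy)-5-[(1S,2S,6R)-7-hydroxy-2-(hydroxymethyl)-6-methyl-1-[(3R)-3-methylpent-4-yn-1-yl]heptyl]furan-3-carboxylate | OC[C@H](C)CCC[C@H](CO)[C@H](CC[C@@H](C)C#C)c1cc(C(=O)OCc2ccccc2)c(OCc2ccccc2)o1 | intermediate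
27 | benzyl 5-[(1S,2S,6R)-7-acetoxy-2-(acetoxymethyl)-6-methyl-1-[(3R)-3-methylpent-4-yn-1-yl]heptyl]-2-(benzyloxy)furan-3-carboxylate (furan–yne, key-step precursor) | CC(=O)OC[C@H](C)CCC[C@H](COC(C)=O)[C@H](CC[C@@H](C)C#C)c1cc(C(=O)OCc2ccccc2)c(OCc2ccccc2)o1 | intermediate
28 | C5–C6 arene oxide of 29 (epoxide between C5–H and C6–OBn, ring A diene C4a=C8a and C7=C8), mixture at the epoxide carbons | CC(=O)OC[C@H](C)CCC[C@H](COC(C)=O)[C@@H]1CC[C@@H](C)C2=C1C=C(C(=O)OCc3ccccc3)C4(OCc3ccccc3)OC24 | intermediate (not isolated)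
29 | benzyl (5R,8S)-3-(benzyloxy)-8-[(2S,6R)-1,7-diacetoxy-6-methylheptan-2-yl]-4-hydroxy-5-methyl-5,6,7,8-tetrahydronaphthalene-2-carboxylate (key-step product) | CC(=O)OC[C@H](C)CCC[C@H](COC(C)=O)[C@@H]1CC[C@@H](C)c2c1cc(C(=O)OCc3ccccc3)c(OCc3ccccc3)c2O | intermediate
30 | (5R,8S)-8-[(2S,6R)-1,7-diacetoxy-6-methylheptan-2-yl]-3,4-dihydroxy-5-methyl-5,6,7,8-tetrahydronaphthalene-2-carboxylic acid | CC(=O)OC[C@H](C)CCC[C@H](COC(C)=O)[C@@H]1CC[C@@H](C)c2c1cc(C(=O)O)c(O)c2O | target

**Step count**

Total: 21 steps.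
Longest linear sequence: 16 steps (6 to 30 through steps 5–14 and 16–21).

**Steps most likely to fail**

1. Step 20 (gold-catalysed cycloisomerisation). The benzyloxyfuran may be ring-opened or debenzylated by adventitious acid before gold engages the alkyne, or the cascade may stall after the first C–C bond because the ester carbonyl is too weak a nucleophile to trap the carbene. The fallback uses only known reaction types and no furan; it sets out from 1,7-diyne 21 and comes back at 29. Conjugate addition of benzyl alcohol to benzyl propiolate (DABCO cat.) gives benzyl (E)-3-(benzyloxy)acrylate F1, and iodination–elimination (NIS, AcOH; then Et3N) gives benzyl (Z)-3-(benzyloxy)-2-iodoacrylate F2. Sonogashira coupling of 21 with F2 (PdCl2(PPh3)2, CuI, Et3N) gives the conjugated enyne F3; TBAF removes the three silyl groups to give the enyne diol F4, which is acetylated (Ac2O, pyridine) to the enyne diacetate F5; acyl Sonogashira coupling of its free alkyne with acetyl chloride (PdCl2(PPh3)2, CuI, Et3N) gives the ynone F6. Heating F6 (toluene, 150–180 °C, BHT) should bring about the intramolecular [4+2] cycloaddition of the conjugated enyne with the ynone (dehydro-Diels–Alder benzannulation), which forms C4a–C8a and C5–C6; isomerisation of the cyclic allene gives the aryl methyl ketone F7. Baeyer–Villiger oxidation (mCPBA, NaHCO3) with migration of the electron-rich aryl group gives the aryl acetate F8, and aminolysis with pyrrolidine at 0 °C, which spares the primary acetates, frees the C5 phenol 29.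

2. Step 17 (cyclopropene to furan). The ring may open on the wrong side, so that the oxygen bonds to the unsubstituted carbon and the 4-substituted furan results, or the alkoxyfuran may decompose on the catalyst. The fallback fixes the regiochemistry through an enol ether; it sets out from 21 and comes back at 25. Gold-catalysed addition of methanol to the terminal alkyne (Ph3PAuNTf2 cat., MeOH, HC(OMe)3) gives the dimethyl ketal F9, and loss of methanol (TMSOTf, iPr2NEt) gives the 2-methoxyalkene F10. Rh2(OAc)4 and 23 then give, by formal [3+2] cycloaddition of the carbenoid with the electron-rich alkene (carbenoid carbon to CH2, carbonyl oxygen to the methoxy-bearing carbon), the 5-methoxy-4,5-dihydrofuran F11, and acid-catalysed loss of methanol (PPTS) gives 25 with the substituent necessarily at the 5-position.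

3. Step 11 (Ireland–Claisen rearrangement). Control of enolate geometry in THF/DMPU may be incomplete, so that the E ketene acetal leaks through and the C1′ epimer forms. The fallback pairs a Z allylic ester with the E ketene acetal from LDA in THF alone; it sets out from aldehyde 11 and acid 5 and comes back at 17 through silyl ester 16. Corey–Fuchs olefination of 11 (CBr4, PPh3) gives the dibromoalkene F12; n-BuLi (2 equiv) followed by N-methoxy-N-methylacetamide gives the ynone F13; asymmetric transfer hydrogenation (RuCl[(R,R)-TsDPEN](p-cymene), iPrOH) gives the (R)-propargylic alcohol F14; semi-hydrogenation (H2, Pd/CaCO3 poisoned with Pb(OAc)2, quinoline) gives the (R,Z)-allylic alcohol F15; esterification with 5 (DCC, DMAP) gives the Z allylic ester F16. LDA in THF without DMPU should give the enolate with the chain trans to O–Li, silylation gives the E ketene acetal F17, and the chair transition state (alkene substituent axial, carbinol methyl equatorial) should give the same silyl ester 16, which LiAlH4 reduces to 17 as before.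

**Further compounds**

F1 | step 20 | benzyl (E)-3-(benzyloxy)acrylate | O=C(OCc1ccccc1)/C=C/OCc1ccccc1
F2 | step 20 | benzyl (Z)-3-(benzyloxy)-2-iodoacrylate | O=C(OCc1ccccc1)/C(I)=C/OCc1ccccc1
F3 | step 20 | enyne from 21 and F2 (benzyl 3-(benzyloxy)-2-alkynylacrylate, silyl groups retained) | CC(C)(C)[Si](C)(C)OC[C@H](C)CCC[C@H](CO[Si](C)(C)C(C)(C)C)[C@H](CC[C@@H](C)C#C[Si](C(C)C)(C(C)C)C(C)C)C#C/C(C(=O)OCc1ccccc1)=C\OCc1ccccc1
F4 | step 20 | enyne diol with free C4 alkyne | OC[C@H](C)CCC[C@H](CO)[C@H](CC[C@@H](C)C#C)C#C/C(C(=O)OCc1ccccc1)=C\OCc1ccccc1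
F5 | step 20 | enyne diacetate | CC(=O)OC[C@H](C)CCC[C@H](COC(C)=O)[C@H](CC[C@@H](C)C#C)C#C/C(C(=O)OCc1ccccc1)=C\OCc1ccccc1
F6 | step 20 | ynone (methyl ketone on the C4 alkyne) | CC(=O)OC[C@H](C)CCC[C@H](COC(C)=O)[C@H](CC[C@@H](C)C#CC(C)=O)C#C/C(C(=O)OCc1ccccc1)=C\OCc1ccccc1
F7 | step 20 | C5-acetyl analogue of 29 (aryl methyl ketone) | CC(=O)OC[C@H](C)CCC[C@H](COC(C)=O)[C@@H]1CC[C@@H](C)c2c1cc(C(=O)OCc3ccccc3)c(OCc3ccccc3)c2C(C)=O
F8 | step 20 | C5 aryl acetate of 29 | CC(=O)OC[C@H](C)CCC[C@H](COC(C)=O)[C@@H]1CC[C@@H](C)c2c1cc(C(=O)OCc3ccccc3)c(OCc3ccccc3)c2OC(C)=O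
F9 | step 17 | dimethyl ketal from 21 (C(CH3)(OCH3)2 in place of the ethynyl group) | CC(C)(C)[Si](C)(C)OC[C@H](C)CCC[C@H](CO[Si](C)(C)C(C)(C)C)[C@H](CC[C@@H](C)C#C[Si](C(C)C)(C(C)C)C(C)C)C(C)(OC)OC
F10 | step 17 | 2-methoxyalkene (C(OCH3)=CH2 in place of the ethynyl group) | CC(C)(C)[Si](C)(C)OC[C@H](C)CCC[C@H](CO[Si](C)(C)C(C)(C)C)[C@H](CC[C@@H](C)C#C[Si](C(C)C)(C(C)C)C(C)C)C(=C)OC
F11 | step 17 | benzyl 2-(benzyloxy)-5-methoxy-5-alkyl-4,5-dihydrofuran-3-carboxylate, mixture at C5 of the dihydrofuran | CC(C)(C)[Si](C)(C)OC[C@H](C)CCC[C@H](CO[Si](C)(C)C(C)(C)C)[C@H](CC[C@@H](C)C#C[Si](C(C)C)(C(C)C)C(C)C)C1(OC)CC(C(=O)OCc2ccccc2)=C(OCc2ccccc2)O1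
F12 | step 11 | (R)-(7,7-dibromo-3-methylhept-6-en-1-yn-1-yl)triisopropylsilane | BrC(Br)=CCC[C@@H](C)C#C[Si](C(C)C)(C(C)C)C(C)C
F13 | step 11 | (R)-7-methyl-9-(triisopropylsilyl)nona-3,8-diyn-2-one | CC(=O)C#CCC[C@@H](C)C#C[Si](C(C)C)(C(C)C)C(C)C
F14 | step 11 | (2R,7R)-7-methyl-9-(triisopropylsilyl)nona-3,8-diyn-2-ol | C[C@@H](O)C#CCC[C@@H](C)C#C[Si](C(C)C)(C(C)C)C(C)C
F15 | step 11 | (2R,3Z,7R)-7-methyl-9-(triisopropylsilyl)non-3-en-8-yn-2-ol | C[C@@H](O)/C=C\CC[C@@H](C)C#C[Si](C(C)C)(C(C)C)C(C)C
F16 | step 11 | (2R,3Z,7R)-7-methyl-9-(triisopropylsilyl)non-3-en-8-yn-2-yl (R)-7-(tert-butyldimethylsilyloxy)-6-methylheptanoate | CC(C)(C)[Si](C)(C)OC[C@H](C)CCCCC(=O)O[C@H](C)/C=C\CC[C@@H](C)C#C[Si](C(C)C)(C(C)C)C(C)C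
F17 | step 11 | tert-butyldimethylsilyl ketene acetal of F16, E geometry (heptanoate chain trans to OSi) | CC(C)(C)[Si](C)(C)OC[C@H](C)CCC/C=C(/O[Si](C)(C)C(C)(C)C)O[C@H](C)/C=C\CC[C@@H](C)C#C[Si](C(C)C)(C(C)C)C(C)C
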